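Minutes are the unit of this comparison: four flasks of one recipe stand for 8.0 min at four temperatures, and two earlier runs are on hand.

| setting | south-west | west | ochre | teal | blue | amber |
|---|---|---|---|---|---|---|
| substrate | 1.5 M | 2.3 M | 2.3 M | 2.3 M | 2.3 M | 2.3 M |
| reagent | 1.61 M | 1.61 M | 1.61 M | 1.61 M | 1.61 M | 1.61 M |
| free catalyst | 2.3 mM | 4.6 mM | 2.3 mM | 2.3 mM | 2.3 mM | 2.3 mM |
| second catalyst | 4.6 mM | 4.6 mM | 4.6 mM | 4.6 mM | 4.6 mM | 4.6 mM |
| temperature | 95 °C | 128 °C | 120 °C | 140 °C | 100 °C | 80 °C |
| remark | run made earlier | run made earlier |  |  |  |  |
| time |  |  | 8.0 min | 8.0 min | 8.0 min | 8.0 min |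

| run | time / min | target / % | substrate / % |
|---|---|---|---|
| south-west | 1.00 | 2.5 | 73.7 |
| south-west | 3.00 | 5.3 | 37.6 |
| south-west | 5.00 | 7.4 | 23.3 |
| south-west | 8.00 | 9.3 | 12.2 |
| south-west | 15.0 | 11.1 | 4.7 |
| west | 0.417 | 5.6 | 34.7 |
| west | 1.33 | 12.3 | 9.0 |
| west | 2.00 | 14.2 | 4.9 |
| west | 3.00 | 14.2 | 3.3 |
| west | 5.00 | 16.3 | 1.3 |

(each reading ± 0.5 percentage points)



* the flask that comes out highest in amount of target, in percent of the substrate charged, or "all alike" when all lie within 1.5 percentage points (ochre / teal / blue / amber / all alike)
* target at the end, in percent of the substrate charged, ochre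
* target at the end, in percent of the substrate charged, teal
* target at the end, in percent of the substrate charged, blue
* target at the end, in percent of the substrate charged, amber

The south-west run seems to contradict itself. Over its first reading the substrate falls at 0.305 /min, but between its last two readings at 0.136 /min, slower at one temperature. The stretch from first to second reading gives 0.336 /min. So the decay reads as pseudo-first-order down to 37.6% of the charge and slows after that, and the early constant is the one to carry.

The west run starts at 2.54 /min with twice the free catalyst. Taking the rate as proportional to free catalyst leaves 1.27 /min, though the substrate charges differ as well. My reckoning therefore uses the doubling step, the rise in temperature that doubles the early constant: 16.0 K.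

Carried down to amber, the step gives 0.160 /min, so 27.9% of the substrate stands at the end. That is 72.1% lost, against the 65 to 70 per cent of the forecast. Carried up to teal, it gives a half-life of 0.325 min, far shorter than the time allowed. Hot flasks should then rank by selectivity, the share of lost substrate found as target: the last readings give 11.6% in the south-west run and a higher 16.5% in the west run.

The forecast named teal, with ochre 14%, teal 15.5%, blue 11.3% and amber 7%, holding that "Ochre and teal should be essentially complete".

The flasks gave teal as highest, with ochre 13.8%, teal 18.9%, blue 7.84% and amber 4.24%.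

    substrate + intermediate → side product (k = 0.00887 /M/s, Ea = 51.0 kJ/mol)
    target ⇌ isomer of the product (K = 1.50, k = 0.00170 /s, Ea = 97.0 kJ/mol, ΔH = −25.0 kJ/mol)
    substrate + free catalyst ⇌ free catalyst + intermediate (K = 0.659, k = 0.815 /M/s, Ea = 56.0 kJ/mol, ΔH = −1.00 kJ/mol)
    reagent + second catalyst + intermediate → second catalyst + target (k = 0.293 /M²/s, Ea = 68.0 kJ/mol)
    (constants at 80 °C)

Amber kept 27.2% of its substrate, against the 27.9% reckoned. The neighbouring repeat of amber at 65 °C, with all amounts and the time held, takes the same doubling step further down: 0.0835 /min, so 51.3% of the substrate should stand. That flask kept 55.5%, more than reckoned. Beside it, in percent of the substrate charged, 36.1% stood as side product, 6.36% as intermediate and 1.84% as target.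

The runs stem from a simulated flask for an exercise, noise included.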